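**Retrosynthetic overview**
- Feature: the 17-membered ring is numbered N1–C2(nonyl)–C3–C4(=O)–N5–C6–C7–C8–N9–C10–C11–C12–C13–N14–C15–C16–C17. The stretch N1–C2–C3–C4(=O)–N5 is a β-amino amide, the dihydro form of a vinylogous urea N1–C2=C3–C4=O. Such an enaminone results when a thioamide carbon (C2) and an α-haloacetamide carbon (C3) are joined through sulfur and the sulfur is then expelled.
- Disconnections: target ⇒ (N-deprotection; H2 across C2=C3, which sets C2) Z-enaminone macrocycle ⇒ (C2=C3, sulfide contraction) 18-membered thioimidate with S between C2 and C3 ⇒ (S–C3) open-chain N1-decanethioyl-N12-bromoacetyl-spermine.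
- Ring order: the single ring is closed first as the 18-membered thia-ring (S–C3 bond). It is then contracted in the same flask to the 17-membered ring (C2–C3 bond, through a transient thiirane).
- Design points: N9 and N14 carry Boc. N5 carries 2,4-dimethoxybenzyl (DMB), so that C3–H and not an amide N–H is the acidic site beside sulfur. N1 stays N–H, which fixes the Z geometry and allows the hydrogenation.
- Chain assembly: spermine supplies the four nitrogens. Methyl decanedithioate (nonyl Grignard reagent, CS2, MeI) supplies C2 with the nonyl group. Bromoacetyl bromide supplies C3 and C4.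

Key step: step 7

Remark (numbering): open-chain compounds carry spermine locants; spermine N1, N4, N9 and N12 become ring N1, N14, N9 and N5.
Remark (ligand): step 8 is written for the ligand enantiomer that gives the R-amine; both mirror-image ligands are commercially available.

**Step 1**
Reactants: 1 1-bromononane; 2 carbon disulfide
Product: 5 methyl decanedithioate, via nonylmagnesium bromide 3 (not isolated), via bromomagnesium decanedithioate 4 (not isolated)
Conditions: Mg, THF, 40 °C; 2, THF, −10 → 0 °C; MeI, 0 °C → rt
Reagents that add atoms: iodomethane CI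
Why: Grignard addition to carbon disulfide gives the dithiocarboxylate, which is S-methylated in the same flask, the standard dithioester synthesis that delivers C2 already at the thiocarbonyl level.

**Step 2**
Reactants: 6 spermine
Product: 8 N1,N12-bis(trifluoroacetyl)-N4,N9-di-Boc-spermine, via N1,N12-bis(trifluoroacetyl)spermine 7 (not isolated)
Conditions: CF3CO2Et (2.1 equiv), MeOH, −78 → 0 °C; then Boc2O (2.5 equiv), 0 °C → rt
Reagents that add atoms: ethyl trifluoroacetate CCOC(=O)C(F)(F)F; di-tert-butyl dicarbonate CC(C)(C)OC(=O)OC(=O)OC(C)(C)C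
Why: ethyl trifluoroacetate acylates only the unhindered primary amines of a polyamine at low temperature, so the following Boc protection can take only the two secondary nitrogens (selective N-acylation, then carbamate formation).

**Step 3**
Reactants: 8 N1,N12-bis(trifluoroacetyl)-N4,N9-di-Boc-spermine
Product: 9 N4,N9-di-Boc-spermine
Conditions: NH3 (7 M in MeOH), rt
Reagents that add atoms: none
Why: trifluoroacetamides undergo ammonolysis at room temperature whereas tert-butyl carbamates are inert to ammonia (orthogonal deprotection).

**Step 4**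
Reactants: 9 N4,N9-di-Boc-spermine; 5 methyl decanedithioate
Product: 10 N1-decanethioyl-N4,N9-di-Boc-spermine
Conditions: 9 (3 equiv), THF, 0 °C; 5 (1 equiv) added slowly, → rt; excess 9 recovered
Reagents that add atoms: none
Why: aminolysis of a dithioester by a primary amine is a mild thioacylation that needs no activator, slow addition to an excess of the symmetrical diamine biases the statistical outcome towards the mono-thioamide, and the dibasic, monobasic and neutral components separate easily.

**Step 5**
Reactants: 10 N1-decanethioyl-N4,N9-di-Boc-spermine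
Product: 12 N1-decanethioyl-N12-DMB-N4,N9-di-Boc-spermine, via N12-arylmethylidene imine 11 (not isolated)
Conditions: 2,4-(MeO)2C6H3CHO (1.0 equiv), 3 Å MS, MeOH, rt; NaBH4, 0 °C
Reagents that add atoms: 2,4-dimethoxybenzaldehyde O=Cc1ccc(OC)cc1OC
Why: stepwise reductive amination (imine formation, then borohydride reduction) stops at the secondary amine, and NaBH4 touches neither the thioamide nor the carbamates.

**Step 6**
Reactants: 12 N1-decanethioyl-N12-DMB-N4,N9-di-Boc-spermine; 13 bromoacetyl bromide
Product: 14 N1-decanethioyl-N12-bromoacetyl-N12-DMB-N4,N9-di-Boc-spermine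
Conditions: 13 (1.05 equiv, added slowly), CH2Cl2/sat. aq NaHCO3, 0 °C, 20 min; cold work-up, kept as a dilute MeCN solution and used the same day
Reagents that add atoms: none
Why: in this Schotten–Baumann N-acylation the secondary amine takes the acyl bromide far faster than amine or thioamide sulfur displaces the primary bromide at 0 °C, the near-stoichiometric charge leaves no acyl bromide for the thioamide, and the hydrogencarbonate phase removes HBr before it can harm the Boc groups.

**Step 7**
Reactants: 14 N1-decanethioyl-N12-bromoacetyl-N12-DMB-N4,N9-di-Boc-spermine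
Product: 17 (Z)-5-DMB-9,14-di-Boc-2-nonyl-1,5,9,14-tetraazacycloheptadec-2-en-4-one, via cyclic thioimidate 15 (not isolated), via C2–C3 episulfide 16 (not isolated)
Conditions: a) Cs2CO3 (3 equiv), 4 Å MS, MeCN, 45 °C, 14 added by syringe pump over 16 h (about 1 mM final); filter, evaporate; b) PPh3 (2 equiv), KOtBu (0.3 equiv), toluene, 110 °C; SiO2
Reagents that add atoms: none
Why: Proposed new method: the caesium thioamidate of 14 attacks C3 through sulfur and expels bromide, an 18-exo-tet thioetherification that closes the only ring of the route as thioimidate 15, with S- over N-alkylation secured by the soft sulfur and the soft primary bromide and ring closure over chain growth secured by the millimolar stationary concentration. tert-Butoxide then removes a C3 proton flanked by sulfur and the tertiary amide carbonyl, the carbanion adds to the imidate carbon C2 in a 3-exo-trig closure to aminothiirane 16, and PPh3 strips the sulfur so that C2=C3 remains and the ring shrinks from 18 to 17 members. The closest known reaction type is the Eschenmoser sulfide contraction, described for N–H thiolactams with bromoacetates under KOtBu/PPh3, for tertiary thiolactams with bromoacetamides and for thia-macrolide contractions, but an N–H thioimidate, an unactivated acetamide CH2 and a macrocycle have not been combined, hence the label. The DMB group on N5 serves this step, because an amide N–H would be deprotonated in preference to C3 and could attack C2 in a 5-exo-trig mode with transfer of the imidoyl group from sulfur to N5. Attack of N1 on C4 (thiazolinone formation) is disfavoured because a tertiary amide is a much poorer acyl donor than the esters for which that path is known. No permanent stereocentre is formed, since the two centres of 16 vanish with the sulfur and the olefin equilibrates through its imine tautomer to the Z isomer held by the N1–H···O=C4 hydrogen bond.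

**Step 8**
Reactants: 17 (Z)-5-DMB-9,14-di-Boc-2-nonyl-1,5,9,14-tetraazacycloheptadec-2-en-4-one
Product: 18 (2R)-5-DMB-9,14-di-Boc-2-nonyl-1,5,9,14-tetraazacycloheptadecan-4-one
Conditions: [Rh(cod)Cl]2 (2.5 mol %), 1-[2-(diphenylphosphino)ferrocenyl]ethyldi-tert-butylphosphine (5.5 mol %, whichever enantiomer of this Josiphos gives 18), H2 (20 bar), CF3CH2OH, 50 °C
Reagents that add atoms: none
Why: Proposed new method: asymmetric hydrogenation with rhodium and a Josiphos ligand is established for Z-β-enamino esters and amides that carry a free NH2 group (the closest known reaction type), where the substrate binds through the carbonyl oxygen and is reduced by way of its imine tautomer, and 17 offers the same Z-configured N1–H···O=C4 array, a tertiary amide donor and a tautomerisable N–H, so the same pathway should operate although N1 bears an alkyl chain and the olefin lies in a macrocycle; the chiral pocket of the ligand directs hydrogen to the Si face of C2, which sets C2 as R.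

**Step 9**
Reactants: 18 (2R)-5-DMB-9,14-di-Boc-2-nonyl-1,5,9,14-tetraazacycloheptadecan-4-one
Product: 19 (2R)-2-nonyl-1,5,9,14-tetraazacycloheptadecan-4-one (target)
Conditions: TFA/iPr3SiH/H2O (90:5:5), rt → 40 °C; evaporate; cold aq NaOH, CHCl3 extraction
Reagents that add atoms: none
Why: in this acidolysis both tert-butyl carbamates fragment to isobutene and CO2, the electron-rich 2,4-dimethoxybenzyl cation leaves the amide nitrogen and is reduced by the silane, and the protonated β-amino amide cannot undergo retro-Michael loss of N1, so C2 keeps its configuration.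

**Compound list**
1 | 1-bromononane | CCCCCCCCCBr | starting material
2 | carbon disulfide | S=C=S | starting material
3 | nonylmagnesium bromide | CCCCCCCCC[Mg]Br | intermediate
4 | bromomagnesium decanedithioate | CCCCCCCCCC(=S)S[Mg]Br | intermediate
5 | methyl decanedithioate | CCCCCCCCCC(=S)SC | intermediate
6 | spermine | NCCCNCCCCNCCCN | starting material
7 | N1,N12-bis(trifluoroacetyl)spermine | FC(F)(F)C(=O)NCCCNCCCCNCCCNC(=O)C(F)(F)F | intermediate
8 | N1,N12-bis(trifluoroacetyl)-N4,N9-di-Boc-spermine | FC(F)(F)C(=O)NCCCN(C(=O)OC(C)(C)C)CCCCN(C(=O)OC(C)(C)C)CCCNC(=O)C(F)(F)F | intermediate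
9 | N4,N9-di-Boc-spermine | NCCCN(C(=O)OC(C)(C)C)CCCCN(C(=O)OC(C)(C)C)CCCN | intermediate
10 | N1-decanethioyl-N4,N9-di-Boc-spermine | CCCCCCCCCC(=S)NCCCN(C(=O)OC(C)(C)C)CCCCN(C(=O)OC(C)(C)C)CCCN | intermediate
11 | (E)-N12-(2,4-dimethoxybenzylidene) imine of 10 | CCCCCCCCCC(=S)NCCCN(C(=O)OC(C)(C)C)CCCCN(C(=O)OC(C)(C)C)CCC/N=C/c1ccc(OC)cc1OC | intermediate
12 | N1-decanethioyl-N12-DMB-N4,N9-di-Boc-spermine | CCCCCCCCCC(=S)NCCCN(C(=O)OC(C)(C)C)CCCCN(C(=O)OC(C)(C)C)CCCNCc1ccc(OC)cc1OC | intermediate
13 | bromoacetyl bromide | BrCC(Br)=O | starting material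
14 | N1-decanethioyl-N12-bromoacetyl-N12-DMB-N4,N9-di-Boc-spermine (key-step precursor) | CCCCCCCCCC(=S)NCCCN(C(=O)OC(C)(C)C)CCCCN(C(=O)OC(C)(C)C)CCCN(Cc1ccc(OC)cc1OC)C(=O)CBr | intermediate
15 | 18-membered cyclic S-alkyl thioimidate (C2=N1, S between C2 and C3) | CCCCCCCCCC1=NCCCN(C(=O)OC(C)(C)C)CCCCN(C(=O)OC(C)(C)C)CCCN(Cc2ccc(OC)cc2OC)C(=O)CS1 | intermediate
16 | C2–C3 episulfide (2-aminothiirane fused to the 17-membered ring, transient, racemic) | CCCCCCCCCC12NCCCN(C(=O)OC(C)(C)C)CCCCN(C(=O)OC(C)(C)C)CCCN(Cc3ccc(OC)cc3OC)C(=O)C1S2 | intermediate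
17 | (Z)-5-DMB-9,14-di-Boc-2-nonyl-1,5,9,14-tetraazacycloheptadec-2-en-4-one (key-step product) | CCCCCCCCC/C1=C/C(=O)N(Cc2ccc(OC)cc2OC)CCCN(C(=O)OC(C)(C)C)CCCCN(C(=O)OC(C)(C)C)CCCN1 | intermediate
18 | (2R)-5-DMB-9,14-di-Boc-2-nonyl-1,5,9,14-tetraazacycloheptadecan-4-one | CCCCCCCCC[C@@H]1CC(=O)N(Cc2ccc(OC)cc2OC)CCCN(C(=O)OC(C)(C)C)CCCCN(C(=O)OC(C)(C)C)CCCN1 | intermediate
19 | (2R)-2-nonyl-1,5,9,14-tetraazacycloheptadecan-4-one | CCCCCCCCC[C@@H]1CC(=O)NCCCNCCCCNCCCN1 | target

**Step count**
Total steps: 9. Longest linear sequence: 8 (steps 2–9, from spermine).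

**Steps most likely to fail**

1. Step 7 (labelled).
What may go wrong: chain growth may compete with ring closure during the S-alkylation. Deprotonation at C3 or addition to the neutral C2=N1 bond may be too slow. Base may strip a proton from the nonyl CH2 next to C2 and expel the thiolate, which reopens the ring.
Fallback: known chemistry, with the ring closed at N1–C2 by enaminone condensation in place of sulfur extrusion. It sets out from 9 and comes back at 17.
- An excess of 9 is reductively alkylated at one end with 2,4-dimethoxybenzaldehyde and NaBH4. This gives N1-(2,4-dimethoxybenzyl)-N4,N9-di-Boc-spermine F1.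
- The remaining primary amine of F1 is masked selectively with CF3CO2Et as the N12-trifluoroacetamide F2.
- Decanoyl chloride and Meldrum's acid (pyridine, CH2Cl2) give 5-(1-hydroxydecylidene)-2,2-dimethyl-1,3-dioxane-4,6-dione F3.
- In refluxing toluene F3 fragments to the acylketene and acylates the DMB-amine of F2, giving the N-DMB 3-oxododecanamide F4.
- K2CO3 in aqueous MeOH frees the primary amine and gives the amino β-keto amide F5.
- F5 is stirred at about 1 mM in toluene with catalytic AcOH and 4 Å sieves, which condenses N1 with the C2 ketone.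
- Enaminone formation is reversible, so oligomers should be corrected to the hydrogen-bonded monomeric ring 17.

2. Step 8 (labelled).
What may go wrong: the product amine may bind to rhodium and slow the turnover. Facial selectivity may be poor if the N-alkyl macrocyclic enaminone cannot adopt the binding geometry of the open-chain primary enaminones.
Fallback: known chemistry, setting out from 17 and coming back at 18.
- NaBH(OAc)3 in AcOH/MeCN at 0 °C protonates C3 and delivers hydride to the iminium carbon C2. This standard reduction of β-enamino carbonyl compounds gives the racemic β-amino amide F6.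
- Preparative chromatography on a chiral stationary phase separates 18 from its (S)-enantiomer F7.

3. Step 6.
What may go wrong: intermolecular S-alkylation may set in early during work-up and concentration. Surplus acyl bromide may attack the thioamide by S-alkylation followed by N-acylation.
Fallback: it sets out from 12 and comes back at 15.
- Chloroacetyl chloride under the same biphasic conditions gives the N12-chloroacetamide F8. It alkylates a neutral thioamide so slowly that it should tolerate chromatography and storage.
- The electrophile is unmasked only in the dilution flask, where NaI (Finkelstein exchange) turns it into the N12-iodoacetamide F9 in the presence of Cs2CO3.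
- Ring closure then gives 15, and part b of step 7 follows.

**Further compounds**
F1 | step 7 | N1-(2,4-dimethoxybenzyl)-N4,N9-di-Boc-spermine | NCCCN(C(=O)OC(C)(C)C)CCCCN(C(=O)OC(C)(C)C)CCCNCc1ccc(OC)cc1OC
F2 | step 7 | N1-(2,4-dimethoxybenzyl)-N12-trifluoroacetyl-N4,N9-di-Boc-spermine | FC(F)(F)C(=O)NCCCN(C(=O)OC(C)(C)C)CCCCN(C(=O)OC(C)(C)C)CCCNCc1ccc(OC)cc1OC
F3 | step 7 | 5-(1-hydroxydecylidene)-2,2-dimethyl-1,3-dioxane-4,6-dione | CCCCCCCCCC(O)=C1C(=O)OC(C)(C)OC1=O
F4 | step 7 | N1-(2,4-dimethoxybenzyl)-N1-(3-oxododecanoyl)-N12-trifluoroacetyl-N4,N9-di-Boc-spermine | FC(F)(F)C(=O)NCCCN(C(=O)OC(C)(C)C)CCCCN(C(=O)OC(C)(C)C)CCCN(Cc1ccc(OC)cc1OC)C(=O)CC(=O)CCCCCCCCC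
F5 | step 7 | N1-(2,4-dimethoxybenzyl)-N1-(3-oxododecanoyl)-N4,N9-di-Boc-spermine | NCCCN(C(=O)OC(C)(C)C)CCCCN(C(=O)OC(C)(C)C)CCCN(Cc1ccc(OC)cc1OC)C(=O)CC(=O)CCCCCCCCC
F6 | step 8 | racemic 5-DMB-9,14-di-Boc-2-nonyl-1,5,9,14-tetraazacycloheptadecan-4-one | CCCCCCCCCC1CC(=O)N(Cc2ccc(OC)cc2OC)CCCN(C(=O)OC(C)(C)C)CCCCN(C(=O)OC(C)(C)C)CCCN1
F7 | step 8 | (2S)-5-DMB-9,14-di-Boc-2-nonyl-1,5,9,14-tetraazacycloheptadecan-4-one | CCCCCCCCC[C@H]1CC(=O)N(Cc2ccc(OC)cc2OC)CCCN(C(=O)OC(C)(C)C)CCCCN(C(=O)OC(C)(C)C)CCCN1
F8 | step 6 | N1-decanethioyl-N12-chloroacetyl-N12-DMB-N4,N9-di-Boc-spermine | CCCCCCCCCC(=S)NCCCN(C(=O)OC(C)(C)C)CCCCN(C(=O)OC(C)(C)C)CCCN(Cc1ccc(OC)cc1OC)C(=O)CCl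
F9 | step 6 | N1-decanethioyl-N12-iodoacetyl-N12-DMB-N4,N9-di-Boc-spermine | CCCCCCCCCC(=S)NCCCN(C(=O)OC(C)(C)C)CCCCN(C(=O)OC(C)(C)C)CCCN(Cc1ccc(OC)cc1OC)C(=O)CI
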